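A direct plan would close the ring by a copper-catalysed [2+2] photobicyclisation of the resolved 1,6-dienol A1, oxidise the adduct to the bicyclic ketone A2, acetylate it, open the five-membered ring by retro-Claisen cleavage to the cis keto acid A3 and exchange the carboxyl group for the alkenyl chain by a nickel-catalysed decarboxylative coupling. Its weakest steps would be: (a) the kinetic resolution with the photobicyclisation onto a trisubstituted alkene, where half of the material would be lost and any exo adduct would erode the enantiomeric purity; (b) the retro-Claisen opening, where hydroxide could attack the acetyl group and return A2; (c) the radical decarboxylative alkenylation at a hindered ring carbon, whose trans outcome would rest on substrate control alone.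

The route rests on the C1–C2 bond of the cyclobutane, the bond that joins the two stereogenic CH carbons (C1 with the alkenyl chain, C2 with the oxobutyl chain next to the gem-dimethyl carbon C3): it is drawn as the C=C bond of an achiral 1-alkyl-4,4-dimethylcyclobutene. One copper hydride catalysed syn-hydroboration then sets both stereocentres together, trans by the geometry of addition and absolute by the ligand, and the C–B bond is exchanged for the alkenyl chain by a stereoretentive Zweifel 1,2-migration. The ring itself comes from a thermal keteniminium–ethylene [2+2]. No resolution, photochemical chirality relay, ring cleavage or radical decarboxylation remains; the ester is made by carboxylate alkylation, so no alcohol is protected.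

Key step: step 4

Assumption: the ligand enantiomer needed in step 4 cannot be predicted with certainty for this substrate; the route is written for the DTBM-SEGPHOS antipode that gives (1S,2R)-11.

Step 1
Reactants: 1 N,N-dimethylisobutyramide; 2 ethylene
Product: 5 2,2-dimethylcyclobutan-1-one, via tetramethylketeniminium triflate 3 (not isolated), via cyclobutaniminium triflate 4 (not isolated)
Conditions: Tf2O, 2,4,6-collidine, ClCH2CH2Cl, ethylene (8 bar), 0 → 70 °C; then aq. NaHCO3, rt
Reagents that add atoms: water, O
Why: Thermal [2+2] cycloaddition of a keteniminium salt with an alkene (Ghosez cyclobutanone synthesis): Tf2O and collidine turn the amide into the tetramethylketeniminium ion, ethylene adds across its C=C bond, and hydrolysis of the cyclobutaniminium salt should give the ketone; no stereocentre is formed.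

Step 2
Reactants: 5 2,2-dimethylcyclobutan-1-one
Product: 7 4,4-dimethylcyclobut-1-en-1-yl trifluoromethanesulfonate, via lithium enolate 6 (not isolated)
Conditions: LDA, THF, −78 °C; then PhNTf2, −78 → 0 °C
Reagents that add atoms: N-phenylbis(trifluoromethanesulfonimide), O=S(=O)(N(c1ccccc1)S(=O)(=O)C(F)(F)F)C(F)(F)F
Why: Enolisation is possible only toward the ring CH2 because the other α-carbon is quaternary, and O-sulfonylation of the lithium enolate with PhNTf2 is the standard enol triflate synthesis; no stereocentre.

Step 3
Reactants: 7 4,4-dimethylcyclobut-1-en-1-yl trifluoromethanesulfonate; 8 2-methyl-2-vinyl-1,3-dioxolane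
Product: 10 2-[2-(4,4-dimethylcyclobut-1-en-1-yl)ethyl]-2-methyl-1,3-dioxolane, via B-alkyl-9-BBN 9 (not isolated)
Conditions: 8, 9-BBN, THF, 0 °C → rt; then 7, PdCl2(dppf) (5 mol%), 3 M aq. K3PO4, DMF, rt → 50 °C
Reagents that add atoms: none
Why: B-alkyl Suzuki–Miyaura coupling: anti-Markovnikov hydroboration of the vinyl ketal gives a primary alkylborane that should transfer its alkyl group to the alkenylpalladium species formed from the triflate, and reductive elimination gives the 1-alkylcyclobutene; no stereocentre.

Step 4
Reactants: 10 2-[2-(4,4-dimethylcyclobut-1-en-1-yl)ethyl]-2-methyl-1,3-dioxolane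
Product: 11 2-[(1S,2R)-3,3-dimethyl-2-[2-(2-methyl-1,3-dioxolan-2-yl)ethyl]cyclobutyl]-4,4,5,5-tetramethyl-1,3,2-dioxaborolane
Conditions: CuCl (5 mol%), DTBM-SEGPHOS (6 mol%) of the appropriate hand, KOtBu (10 mol%), HBpin (1.5 equiv), THF, rt
Reagents that add atoms: pinacolborane, [H]B1OC(C)(C)C(C)(C)O1
Why: Proposed new method: a ligated copper hydride (formed from CuCl, KOtBu and HBpin) should insert the strained ring C=C bond in a syn fashion with copper at the unsubstituted alkene carbon and hydride at the alkyl-bearing one, and σ-bond metathesis of the secondary cyclobutyl–copper bond with HBpin, which proceeds with retention, should release the boronic ester and regenerate the hydride. The closest known reaction types are the copper hydride catalysed enantioselective hydroboration of internal alkenes with HBpin and the copper hydride catalysed hydroamination of 1-substituted cyclobutenes, in which ring strain makes a trisubstituted alkene reactive. No ring is closed. Both new stereocentres are set in the insertion: their relative configuration (boron trans to the side chain) follows from syn addition of H and Cu across the ring alkene, and their absolute configuration from the face chosen by the chiral bisphosphine. The step needs regioselectivity, secured by the gem-dimethyl carbon and the side chain, which leave room at the substituted carbon only for hydride, and enantiofacial selectivity, which rests on the ligand alone because the substrate is achiral. The ketal is inert to the copper hydride, and no other alkene or carbonyl group is present.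

Step 5
Reactants: 12 5-chloropent-1-yne
Product: 14 2-bromo-5-chloropent-1-ene, via (Z)-2-bromoalkenyl-9-BBN adduct 13 (not isolated)
Conditions: B-bromo-9-BBN, CH2Cl2, 0 °C; then AcOH, rt
Reagents that add atoms: B-bromo-9-borabicyclo[3.3.1]nonane, BrB1C2CCCC1CCC2
Why: Bromoboration of a terminal alkyne: syn addition of B–Br places bromine on the internal carbon, and protodeboronation by acetic acid should leave the 2-bromo-1-alkene with the primary chloride untouched; no stereocentre.

Step 6
Reactants: 11 2-[(1S,2R)-3,3-dimethyl-2-[2-(2-methyl-1,3-dioxolan-2-yl)ethyl]cyclobutyl]-4,4,5,5-tetramethyl-1,3,2-dioxaborolane; 14 2-bromo-5-chloropent-1-ene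
Product: 18 2-[2-[(1R,4S)-4-(5-chloropent-1-en-2-yl)-2,2-dimethylcyclobutyl]ethyl]-2-methyl-1,3-dioxolane, via alkenyllithium 15 (not isolated), via lithium boronate complex 16 (not isolated), via β-iodoalkyl boronic ester 17 (not isolated)
Conditions: 14, t-BuLi (2 equiv), Et2O, −78 °C; add 11 in THF, −78 °C; then I2 (THF), then NaOMe (MeOH), −78 °C → rt; aq. Na2S2O3
Reagents that add atoms: none
Why: Zweifel olefination: bromine–lithium exchange gives the alkenyllithium (the remote chloride is tolerated at −78 °C), which adds to boron; iodine then triggers the 1,2-migration of the cyclobutyl group from boron to carbon with retention at the migrating carbon, and methoxide induces anti elimination of boron and iodine, so both ring stereocentres should be carried unchanged into the trans product.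

Step 7
Reactants: 18 2-[2-[(1R,4S)-4-(5-chloropent-1-en-2-yl)-2,2-dimethylcyclobutyl]ethyl]-2-methyl-1,3-dioxolane; 19 linoleic acid
Product: 21 4-[(1S,2R)-3,3-dimethyl-2-[2-(2-methyl-1,3-dioxolan-2-yl)ethyl]cyclobutyl]pent-4-en-1-yl (9Z,12Z)-octadeca-9,12-dienoate, via caesium linoleate 20 (not isolated)
Conditions: Cs2CO3, NaI (cat.), DMF, 50 °C, argon, dark
Reagents that add atoms: none
Why: SN2 O-alkylation of a caesium carboxylate by the primary chloride (iodide catalysis, Finkelstein exchange in the flask) should form the ester without any protecting group on oxygen and leave the ketal, the skipped (Z,Z)-diene and the ring stereocentres untouched.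

Step 8
Reactants: 21 4-[(1S,2R)-3,3-dimethyl-2-[2-(2-methyl-1,3-dioxolan-2-yl)ethyl]cyclobutyl]pent-4-en-1-yl (9Z,12Z)-octadeca-9,12-dienoate
Product: 22 4-[(1S,2R)-3,3-dimethyl-2-(3-oxobutyl)cyclobutyl]pent-4-en-1-yl (9Z,12Z)-octadeca-9,12-dienoate
Conditions: 1 M aq. HCl, THF, 0 °C → rt
Reagents that add atoms: water, O
Why: Acid-catalysed hydrolysis of the dioxolane (ketal deprotection) under mild conditions should free the methyl ketone without touching the ester, the skipped diene, the 1,1-disubstituted alkene or the ring stereocentres, neither of which is epimerisable.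

**Compound list**
1 | N,N-dimethylisobutyramide (N,N,2-trimethylpropanamide) | CC(C)C(=O)N(C)C | starting material
2 | ethylene | C=C | starting material
3 | dimethyl(2-methylprop-1-en-1-ylidene)ammonium trifluoromethanesulfonate (tetramethylketeniminium triflate) | CC(C)=C=[N+](C)C.[O-]S(=O)(=O)C(F)(F)F | intermediate (not isolated)
4 | (2,2-dimethylcyclobutylidene)dimethylammonium trifluoromethanesulfonate | CC1(C)CCC1=[N+](C)C.[O-]S(=O)(=O)C(F)(F)F | intermediate (not isolated)
5 | 2,2-dimethylcyclobutan-1-one | CC1(C)CCC1=O | intermediate
6 | lithium 4,4-dimethylcyclobut-1-en-1-olate | CC1(C)CC=C1[O-].[Li+] | intermediate (not isolated)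
7 | 4,4-dimethylcyclobut-1-en-1-yl trifluoromethanesulfonate | CC1(C)CC=C1OS(=O)(=O)C(F)(F)F | intermediate
8 | 2-methyl-2-vinyl-1,3-dioxolane (2-ethenyl-2-methyl-1,3-dioxolane) | C=CC1(C)OCCO1 | starting material
9 | 9-[2-(2-methyl-1,3-dioxolan-2-yl)ethyl]-9-borabicyclo[3.3.1]nonane | CC1(CCB2C3CCCC2CCC3)OCCO1 | intermediate (not isolated)
10 | 2-[2-(4,4-dimethylcyclobut-1-en-1-yl)ethyl]-2-methyl-1,3-dioxolane | CC1(CCC2=CCC2(C)C)OCCO1 | intermediate
11 | 2-[(1S,2R)-3,3-dimethyl-2-[2-(2-methyl-1,3-dioxolan-2-yl)ethyl]cyclobutyl]-4,4,5,5-tetramethyl-1,3,2-dioxaborolane (boron trans to the side chain) | CC1(C)OB(OC1(C)C)[C@H]2CC(C)(C)[C@@H]2CCC3(C)OCCO3 | intermediate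
12 | 5-chloropent-1-yne | C#CCCCCl | starting material
13 | 9-[(1Z)-2-bromo-5-chloropent-1-en-1-yl]-9-borabicyclo[3.3.1]nonane | Br/C(CCCCl)=C\B1C2CCCC1CCC2 | intermediate (not isolated)
14 | 2-bromo-5-chloropent-1-ene | C=C(Br)CCCCl | intermediate
15 | (5-chloropent-1-en-2-yl)lithium | [Li]C(=C)CCCCl | intermediate (not isolated)
16 | lithium (5-chloropent-1-en-2-yl)[(1S,2R)-3,3-dimethyl-2-[2-(2-methyl-1,3-dioxolan-2-yl)ethyl]cyclobutyl](2,3-dimethylbutane-2,3-diolato)borate | C=C(CCCCl)[B-]1(OC(C)(C)C(C)(C)O1)[C@H]2CC(C)(C)[C@@H]2CCC3(C)OCCO3.[Li+] | intermediate (not isolated)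
17 | 2-[5-chloro-1-iodo-2-[(1S,2R)-3,3-dimethyl-2-[2-(2-methyl-1,3-dioxolan-2-yl)ethyl]cyclobutyl]pentan-2-yl]-4,4,5,5-tetramethyl-1,3,2-dioxaborolane (both epimers at the boron-bearing carbon) | ClCCCC(CI)(B1OC(C)(C)C(C)(C)O1)[C@H]2CC(C)(C)[C@@H]2CCC3(C)OCCO3 | intermediate (not isolated)
18 | 2-[2-[(1R,4S)-4-(5-chloropent-1-en-2-yl)-2,2-dimethylcyclobutyl]ethyl]-2-methyl-1,3-dioxolane (trans) | C=C(CCCCl)[C@H]1CC(C)(C)[C@@H]1CCC2(C)OCCO2 | intermediate
19 | linoleic acid, (9Z,12Z)-octadeca-9,12-dienoic acid | CCCCC/C=C\C/C=C\CCCCCCCC(=O)O | starting material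
20 | caesium (9Z,12Z)-octadeca-9,12-dienoate | CCCCC/C=C\C/C=C\CCCCCCCC(=O)[O-].[Cs+] | intermediate (not isolated)
21 | 4-[(1S,2R)-3,3-dimethyl-2-[2-(2-methyl-1,3-dioxolan-2-yl)ethyl]cyclobutyl]pent-4-en-1-yl (9Z,12Z)-octadeca-9,12-dienoate | C=C(CCCOC(=O)CCCCCCC/C=C\C/C=C\CCCCC)[C@H]1CC(C)(C)[C@@H]1CCC2(C)OCCO2 | intermediate
22 | 4-[(1S,2R)-3,3-dimethyl-2-(3-oxobutyl)cyclobutyl]pent-4-en-1-yl (9Z,12Z)-octadeca-9,12-dienoate | C=C(CCCOC(=O)CCCCCCC/C=C\C/C=C\CCCCC)[C@H]1CC(C)(C)[C@@H]1CCC(C)=O | target

Total step count: 8. Longest linear sequence: 7 steps (steps 1, 2, 3, 4, 6, 7 and 8).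

Steps most likely to fail:

Step 4. The hydride may insert too slowly into the hindered trisubstituted alkene, the facial discrimination may be insufficient, or the cyclobutylcopper intermediate may open by β-carbon elimination before it meets the borane. The fallback is known chemistry and uses reagent control in place of catalyst control. Setting out from 10, hydroboration with monoisopinocampheylborane prepared from (+)-α-pinene (Et2O, −25 °C) would give the dialkylborane [(1S,2R)-3,3-dimethyl-2-[2-(2-methyl-1,3-dioxolan-2-yl)ethyl]cyclobutyl](isopinocampheyl)borane F1. By analogy with the addition of this reagent to 1-methylcyclopentene, F1 is expected to carry the required configuration, and its crystallisation should raise the enantiomeric purity. Acetaldehyde would then expel α-pinene to give the diethyl boronate F2, and exchange with pinacol would come back to 11. The reagent from (−)-α-pinene would be used if the sense proved opposite.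

Step 6. Formation of the hindered boronate complex may be incomplete, the chloro-substituted alkenyllithium may decompose on warming, or iodine may attack the product alkene. The fallback replaces the boronate rearrangement by a radical cross-coupling. Setting out from 11, KHF2 (MeOH/H2O) would give potassium trifluoro[(1S,2R)-3,3-dimethyl-2-[2-(2-methyl-1,3-dioxolan-2-yl)ethyl]cyclobutyl]borate F3. A photoredox/nickel dual-catalysed coupling of F3 with 14 (Ir[dF(CF3)ppy]2(bpy)PF6, NiCl2·glyme, 4,4′-di-tert-butyl-2,2′-bipyridine, Cs2CO3, dioxane, blue light) would come back to 18. The ring radical should be captured by nickel on the face away from the neighbouring chain, so the trans isomer should again prevail, now by substrate control.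

Step 3. The strained enol triflate may hydrolyse back to 5 under the aqueous base, or transfer of the alkyl group from boron may be slow. The fallback reverses the polarity and uses the ring as the nucleophile. Setting out from 5, condensation with 2,4,6-triisopropylbenzenesulfonohydrazide would give N'-(2,2-dimethylcyclobutylidene)-2,4,6-tri(propan-2-yl)benzenesulfonohydrazide F4. A Shapiro reaction (n-BuLi, 2 equiv, THF/TMEDA, −78 → 0 °C) would give (4,4-dimethylcyclobut-1-en-1-yl)lithium F5, and alkylation with commercial 2-(2-bromoethyl)-2-methyl-1,3-dioxolane would come back to 10 without the triflate 7.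

**Further compounds**
F1 | step 4 | [(1S,2R)-3,3-dimethyl-2-[2-(2-methyl-1,3-dioxolan-2-yl)ethyl]cyclobutyl](isopinocampheyl)borane, isopinocampheyl group from (+)-α-pinene | C[C@H]1[C@H](B[C@H]3CC(C)(C)[C@@H]3CCC4(C)OCCO4)C[C@@H]2C[C@H]1C2(C)C
F2 | step 4 | diethyl [(1S,2R)-3,3-dimethyl-2-[2-(2-methyl-1,3-dioxolan-2-yl)ethyl]cyclobutyl]boronate | CCOB(OCC)[C@H]1CC(C)(C)[C@@H]1CCC2(C)OCCO2
F3 | step 6 | potassium trifluoro[(1S,2R)-3,3-dimethyl-2-[2-(2-methyl-1,3-dioxolan-2-yl)ethyl]cyclobutyl]borate | F[B-](F)(F)[C@H]1CC(C)(C)[C@@H]1CCC2(C)OCCO2.[K+]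
F4 | step 3 | N'-(2,2-dimethylcyclobutylidene)-2,4,6-tri(propan-2-yl)benzenesulfonohydrazide (C=N geometry not defined) | CC1(C)CCC1=NNS(=O)(=O)c2c(C(C)C)cc(C(C)C)cc2C(C)C
F5 | step 3 | (4,4-dimethylcyclobut-1-en-1-yl)lithium | [Li]C1=CCC1(C)C
A1 | direct plan | (3S)-7-methylocta-1,6-dien-3-ol | C=C[C@@H](O)CCC=C(C)C
A2 | direct plan | (1R,5R)-6,6-dimethylbicyclo[3.2.0]heptan-2-one | O=C1CC[C@@H]2[C@H]1CC2(C)C
A3 | direct plan | (1R,2R)-3,3-dimethyl-2-(3-oxobutyl)cyclobutane-1-carboxylic acid (cis) | OC(=O)[C@@H]1CC(C)(C)[C@@H]1CCC(C)=O
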